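**Easy step.** Solid J goes into solution as D and ends as L in a closed, stirred, isothermal flask, and I want what stands there at 5.0 d from a charge of 1.0 M.

| flask | J | remark | time |
|---|---|---|---|
| midnight | 0.50 M | run made earlier |  |
| spring | 0.75 M | run made earlier |  |
| flask | 1.0 M |  | 5.0 d |

| run | time / d | J / % | L / % | D / % |
|---|---|---|---|---|
| midnight | 0.250 | 56.2 | 28.0 | 12.2 |
| midnight | 0.833 | 0.2 | 93.7 | 5.3 |
| midnight | 1.25 | 0 | 96.1 | 5.4 |
| midnight | 2.00 | 0 | 95.9 | 6.4 |
| midnight | 3.00 | 0 | 96.0 | 4.2 |
| midnight | 4.00 | 0.2 | 96.0 | 4.5 |
| spring | 0.250 | 71.7 | 19.6 | 8.6 |
| spring | 0.833 | 27.3 | 65.5 | 9.4 |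
| spring | 1.25 | 0.2 | 95.7 | 5.5 |
| spring | 2.00 | 0 | 96.5 | 3.6 |
| spring | 3.00 | 0 | 97.1 | 3.3 |
| spring | 4.00 | 1.0 | 96.3 | 3.5 |

(scatter of a reading: 1 percentage point)

- at the start none of J is in solution
- what has only dissolved of J counts as not reacted
- a reading or a percentage of L counts all its forms, free or not
- the reaction counts as stopped when no species that holds the J changes by six tenths of a point or more over the second half of the time
- D means what is dissolved; the solid is not counted in it

- the state of affairs at 5.0 d: stopped, and by what, or still going (for what has run out or reacted, a solid counts together with what of it has only dissolved) (all of J has reacted / forward and back rates have come level / it is still moving)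
- part of the J that has turned into other species by 5.0 d (what has only dissolved does not count)
- the L standing at 5.0 d, as a percentage of the J charged
- the D standing at 5.0 d, as a percentage of the J charged

**Draining J.** Between 0.250 d and 0.833 d the spring run loses 44.4% of its charge of J. Taken as the same amount per day, that empties the flask's larger charge in about 1.75 d, less than the time asked. At 2.00 d both runs read J at 0%, and from then on D and L merely scatter, so I freeze them.

**Two ways.** I carry the residue, the fraction of the flask's charge standing as D once the readings have stopped moving, and I take the amount of D as equal across charges, so the fraction scales inversely with charge. This is a residue under thermodynamic control. The runs only lean that way: the midnight shortfall of L below its own charge, read as the average from 2.00 d on, 4.03%, exceeds the spring one, 3.37%. Scaling these shortfalls to the flask and averaging gives 2.27%. The D readings, scaled the same way, give 2.56%.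

**The cheat.** The ways part in the midnight run. At 2.00 d its D and L add to 102% of the charge, and its L there matches its neighbours, so I distrust that D reading of 6.4%. Without it the D way gives 2.39%, close to the shortfall way. I commit to D at 2.27%, with L and conversion at 97.7%, stopped at balance.

**The forecast.** The forecast says forward and back rates have come level, with conversion 97.4%, L 97.4% and D 2.6%, a D above mine, on the ground that the “concentration is fixed, not the L/D ratio”.

**The result.** At 5.0 d in the flask forward and back rates have come level, with conversion 97.8%, L 97.8% and D 2.16%.

    D ⇌ L (K = 1.90, k = 1.60 × 10⁻⁴ s⁻¹)
    J ⇌ D, rate k2*(cs2 - [D]) while solid is left; crystals form when [D] > cs2 (solubility = 0.0650 M, k = 0.00330 s⁻¹)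
    Q ⇌ L, rate k3*(cs3 - [L]) while solid is left; crystals form when [L] > cs3 (solubility = 41.0 mM, k = 0.0200 s⁻¹)

**The residue checked.** The flask's D lies 0.11 percentage points below my residue, and at 5.00 d the crystals Q hold 93.7% of the charge, counted within L. The limit of solubility of L is the main reason for this conversion: the same flask without it converts 12.3% instead of 97.8%. Carried to a charge of 0.301 M at the same time, the residue gives D at 7.54% and conversion at 92.5%, and that flask's conversion stands at 92.8%.

(The runs are calculated for substances that don't exist, and the scatter is random.)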